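Which of these flasks holds the highest share of its Z as Z.E when read, and how much does each hold?

| setting | theta | epsilon | gamma | delta |
|---|---|---|---|---|
| Z | 2.0 M | 2.0 M | 2.0 M | 2.0 M |
| E | 2.20 M | 2.20 M | 2.20 M | 2.20 M |
| time | 20 h | 20 h | 20 h | 20 h |
| remark | at −25 °C until 10 h, from then on at 25 °C |  |  |  |
| temperature |  | 25 °C | 0 °C | −25 °C |

    Z + Z.E → Z.Z.E (k1 = 0.0597 /M/h, Ea1 = 68.0 kJ/mol)
    Z + E → Z.E (k2 = 1.99 /M/h, Ea2 = 68.0 kJ/mol)
    Z + 2 E → D (k3 = 0.0180 /M²/h, Ea3 = 65.0 kJ/mol)
    Z.E → J (k4 = 0.0638 /h, Ea4 = 101 kJ/mol)
    (constants at 25 °C)

- percentages count the Z that a species holds: one Z.Z.E counts as two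
- two of one species on the left: rate k times its square, two consumed each time
- the constants hold at 25 °C; other temperatures follow from the activation energies

* the flask that comes out highest in amount of Z.E, in percent of the Z charged, or "all alike" when all lie within 1.5 percentage points (theta / epsilon / gamma / delta / all alike)
* Z.E at the end, in percent of the Z charged, theta
* Z.E at the end, in percent of the Z charged, epsilon
* Z.E at the end, in percent of the Z charged, gamma
* Z.E at the end, in percent of the Z charged, delta

I asked first what the end state must be. Z is the limiting reagent, since c(Z) starts below c(E), and Z.E has steps leaving it, to J and to Z.Z.E, with none returning, so Z.E is a passing stock. What a reading finds therefore depends on how fast that stock fills and how fast it drains. I reckoned the step Z + E → Z.E alone for filling, because at the start of delta it uses Z 39 times faster than the step to D, and its constant stands above that of Z + Z.E → Z.Z.E.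

The filling time, the inverse of the filling constant at the flask's temperature times the geometric mean of the charges, came to 60.2 h in delta. With charges taken as equal, the share filled by time t is t/(t + filling time), which gave 24.9 % for delta. My second way was the exact second-order integral with unequal charges: the ratio c(E)/c(Z) had to grow from 1.10 to 1.14, which gave 26.1 %. The two parted by 1.2 percentage points, and the first way was the one that cheated, since it replaces the unequal charges with a mean. I trusted the integral for delta, where the draining time, the inverse of the constant of Z.E → J, was 57600 h, far beyond 20 h.

For gamma and epsilon I took the filled share of the first way, as a rough figure, and multiplied it by exp(−t/draining time), as if the stock had stood from the start. Gamma, with filling time 2.95 h and draining time 653 h, gave 84.5 %. Epsilon, with 0.240 h and 15.7 h, gave 27.6 %. Theta fills quickly once warm, so I reckoned as if its whole charge stood as Z.E and drained from 10 h onward, which gave 52.8 %. I committed to gamma as highest.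

The forecast named gamma, with 49.7 % for theta, 26.4 % for epsilon, 83.4 % for gamma and 25.8 % for delta, writing of epsilon that “Z is gone within a few hours”.

The simulation gave 49.8 % in theta, 26.4 % in epsilon, 83.3 % in gamma and 25.8 % in delta, so gamma came out highest, and my theta lay 3.0 points high, beside 7.39 % of Z.Z.E in that flask. From the coldest to the hottest flask, draining sped up by a factor of 3700 and filling by 250. When read at 20.0 h, delta, with its filling time of 60.2 h, held 73.4 % of Z beside 0.577 % of D and 0.219 % of Z.Z.E, while epsilon held 65.2 % of J.

The delta flask read at 12 h has the same filling time, which gives 16.6 %. The computed value was 17.3 %.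

(The rate constants stand for no real mixture, and the outcome is calculated.)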